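**Strategy.** The synthesis rests on disconnecting the ring-fusion bond C5–C10 (labdane numbering) together with C8–C9, which opens both rings of the decalin to an acyclic triene. The key step exploits the fact that C5, the fusion carbon, lies next to the oxygenated C6 of ring B, while C10 is β to C11: C5 becomes the terminus of a 2-silyloxydiene (C5=C6–C7=C8) and C9=C10 an N-enoyl oxazolidinone. One Lewis-acid-promoted, auxiliary-controlled intramolecular Diels–Alder reaction then closes ring A (tether ring) and ring B (cycloadduct) and sets the quaternary C10. The triene comes from geranic acid by tert-alkylation of a pentenone silyl dienol ether; afterwards C8–OH and C6–OH are installed and the side chain is attached by B-alkyl Suzuki coupling.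

Key step: step 6

Remarks on the chemistry
- Numbering: atom labels C1–C20 follow labdane numbering (ring A: C1–C5 and C10; ring B: C5–C10; C4 gem-dimethyl; C10 angular methyl; C9 bears the chain C11–C16; C6 and C8 carry the hydroxyl groups). In names, bicyclic compounds are numbered as naphthalenes (C1 = labdane C9, C2 = C8, C3 = C7, C4 = C6, C4a = C5, C5 = C4, C8a = C10). "Lower face" is the face of the 8a-methyl group.
- Assumption: geranic acid is used as the commercial (2E) isomer (the same acid is obtained by saponification of methyl geranate).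
- Choice of auxiliary: in the chelate model of step 6, C5 attacks the face of C10 opposite the benzyl group of the s-cis chelated imide. For the 2E enoyl unit this predicts that the (R)-auxiliary gives the 10R (8aR) configuration of the target.
- Assumption: O-triflation of methyl acetoacetate under non-chelating (tetraalkylammonium) conditions gives the E enol triflate; chelating lithium conditions would give the Z isomer.

Step 1
Reactants: 1 (2E)-3,7-dimethylocta-2,6-dienoic acid (geranic acid); 2 (4R)-4-benzyl-1,3-oxazolidin-2-one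
Product: 4 (4R)-4-benzyl-3-[(2E)-3,7-dimethylocta-2,6-dienoyl]-1,3-oxazolidin-2-one, via mixed pivalic anhydride 3 (not isolated)
Conditions: PivCl, Et3N, THF, −20 °C; then LiCl, 2, −20 °C to rt
Reagents that add atoms: none
Why: N-acylation of the oxazolidinone through the mixed pivalic anhydride (LiCl-assisted) should give the enoyl imide without touching the 2E double bond; no stereocentre is formed.

Step 2
Reactants: 4
Product: 5 (4R)-4-benzyl-3-[(2E)-7-chloro-3,7-dimethyloct-2-enoyl]-1,3-oxazolidin-2-one
Conditions: HCl (g), CH2Cl2, −78 to −20 °C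
Reagents that add atoms: hydrogen chloride, Cl
Why: Markovnikov hydrochlorination should occur only at the electron-rich 6,7-alkene (tertiary cation), the conjugated enoyl alkene being deactivated; no stereocentre is formed.

Step 3
Reactants: 6 (3E)-pent-3-en-2-one
Product: 7 (3E)-2-(trimethylsilyloxy)penta-1,3-diene
Conditions: TMSOTf, Et3N, Et2O, 0 °C
Reagents that add atoms: trimethylsilyl triflate, C[Si](C)(C)OS(=O)(=O)C(F)(F)F
Why: Soft enolisation of the enone at the α′-methyl group (silyl triflate and amine) should give the cross-conjugated 2-silyloxydiene with the E-propenyl unit unchanged.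

Step 4
Reactants: 5; 7
Product: 8 (4R)-4-benzyl-3-[(2E,10E)-3,7,7-trimethyl-9-oxododeca-2,10-dienoyl]-1,3-oxazolidin-2-one
Conditions: TiCl4 (2.5 equiv), CH2Cl2, −78 °C, 15 min; aq. NaHCO3
Reagents that add atoms: none
Why: Lewis-acid-mediated α-tert-alkylation of a silyl enol ether (SN1 alkylation): TiCl4 ionises the tertiary chloride and the cation is captured by the unsubstituted terminus of the silyloxydiene, which after loss of the silyl group forms the C4–C5 bond, the quaternary C4 and the E-enone; ionisation and capture should outpace conjugate addition to the hindered β,β-disubstituted chelated imide.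

Step 5
Reactants: 8
Product: 9 (4R)-4-benzyl-3-[(2E,8Z,10E)-9-(tert-butyldimethylsilyloxy)-3,7,7-trimethyldodeca-2,8,10-trienoyl]-1,3-oxazolidin-2-one
Conditions: TBSOTf, Et3N, CH2Cl2, −78 to 0 °C
Reagents that add atoms: tert-butyldimethylsilyl triflate, CC(C)(C)[Si](C)(C)OS(=O)(=O)C(F)(F)F
Why: Soft enolisation of the enone at the α′-methylene (C5) should give the 2-silyloxydiene with the 8Z enol ether geometry (tether and silyloxy group cis), the geometry expected for silyl triflate and amine enolisation of a ketone.

Step 6
Reactants: 9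
Product: 10 (4R)-4-benzyl-3-{[4-(tert-butyldimethylsilyloxy)-2,5,5,8a-tetramethyl-1,2,4a,5,6,7,8,8a-octahydronaphthalen-1-yl]carbonyl}-1,3-oxazolidin-2-one (8aR as in the target; 4a-H on the upper face; 1-acyl and 2-methyl on the lower face)
Conditions: Me2AlCl (1.5 equiv), CH2Cl2, −78 to −30 °C
Reagents that add atoms: none
Why: Me2AlCl converts the imide into its cationic chelate (both carbonyl groups on aluminium, enoyl unit s-cis), and the electron-rich 2-silyloxydiene C5=C6–C7=C8 adds to the activated C9=C10 bond in a concerted but strongly asynchronous intramolecular Diels–Alder reaction in which the C5–C10 bond (diene terminus to the β-carbon of the imide) runs ahead of C8–C9; the closest known reaction type is the Lewis-acid-promoted intramolecular Diels–Alder reaction of triene N-acyl oxazolidinones, with the Mukaiyama–Michael addition as its polar limit. Ring A closes as the six-membered tether ring (C1–C4 chain, exo attack of C5 on C10) and ring B as the new cyclohexene of the [4+2] addition. C10 is controlled by the auxiliary, whose benzyl group shields one face of the chelated s-cis enoyl unit so that C5 adds to the other face, which gives 10R with the (R)-auxiliary. C5 follows from the endo transition state with a chair-like tether (trans ring fusion), C9 from the E geometry of the dienophile (acyl group cis to the angular methyl) and C8 from the E geometry of the propenyl unit. Regioselectivity is secured by the tether and by matched polarity (nucleophilic diene terminus on the acceptor β-carbon), and the gem-dimethyl group on the tether favours the folded conformer. Only the facial selectivity at C10 is indispensable, because C8 becomes trigonal in step 10 and C5 and C9 can be equilibrated to the wanted trans-fused, equatorial arrangement.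

Step 7
Reactants: 10
Product: 11 [4-(tert-butyldimethylsilyloxy)-2,5,5,8a-tetramethyl-1,2,4a,5,6,7,8,8a-octahydronaphthalen-1-yl]methanol (configuration as in 10)
Conditions: LiBH4, MeOH (1 equiv), THF, 0 °C
Reagents that add atoms: none
Why: Reductive cleavage of the N-acyl oxazolidinone by LiBH4 should give the primary alcohol at C11 and return the auxiliary, while the silyl enol ether keeps C6 masked; no stereocentre is touched.

Step 8
Reactants: 11
Product: 12 4-(tert-butyldimethylsilyloxy)-2,5,5,8a-tetramethyl-1,2,4a,5,6,7,8,8a-octahydronaphthalene-1-carbaldehyde (configuration as in 10)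
Conditions: Dess–Martin periodinane, pyridine, CH2Cl2, 0 °C
Reagents that add atoms: none
Why: Buffered Dess–Martin oxidation should give the aldehyde without hydrolysing the silyl enol ether; C9 already has the more stable equatorial configuration, so epimerisation is not expected.

Step 9
Reactants: 12
Product: 13 tert-butyl[(1-ethenyl-2,5,5,8a-tetramethyl-1,2,4a,5,6,7,8,8a-octahydronaphthalen-4-yl)oxy]dimethylsilane (configuration as in 10)
Conditions: Ph3PCH3Br, KOt-Bu, THF, 0 °C to rt
Reagents that add atoms: methyltriphenylphosphonium bromide, C[P+](c1ccccc1)(c1ccccc1)c1ccccc1.[Br-]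
Why: Wittig methylenation should convert the hindered aldehyde into the C11=C12 vinyl group; it is placed before the C8 hydroxyl group is introduced so that no β-hydroxy aldehyde (retro-aldol risk) is ever formed.

Step 10
Reactants: 13
Product: 14 1-ethenyl-2,5,5,8a-tetramethyl-4a,5,6,7,8,8a-hexahydronaphthalen-4(1H)-one (8aS; 1-ethenyl on the lower face; 4a-H on the upper face)
Conditions: Pd(OAc)2 (1.1 equiv), MeCN, rt
Reagents that add atoms: none
Why: Saegusa–Ito oxidation: the silyl enol ether gives a palladium enolate at C7 whose only β-hydrogen is on C8, so β-hydride elimination should give the C7=C8 enone and remove the C8 stereocentre.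

Step 11
Reactants: 14
Product: 16 1-ethenyl-2-hydroxy-2,5,5,8a-tetramethyloctahydronaphthalen-4(1H)-one (2-OH on the upper face; 2-methyl on the lower face), via β-boryl ketone 15 (not isolated)
Conditions: B2pin2, CuCl (5 mol %), Xantphos (5 mol %), NaOt-Bu (10 mol %), MeOH (2 equiv), THF, rt; then NaBO3·4H2O, THF/H2O, rt
Reagents that add atoms: bis(pinacolato)diboron, CC1(C)OB(OC1(C)C)B1OC(C)(C)C(C)(C)O1 (boron of 15 only); sodium perborate, [Na+].[O-]OB=O (oxygen of 16)
Why: Copper-catalysed conjugate borylation followed by stereoretentive C–B oxidation: the boryl copper species should add to C8 from the face opposite the axial angular methyl group and the neighbouring vinyl group, which places the oxygen equatorial and the C8 methyl axial as in the target, while the catalytic alkoxide equilibrates C5 (α to the ketone) to the trans ring fusion.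

Step 12
Reactants: 16
Product: 17 (1S,2S,4R,4aR,8aR)-1-ethenyl-2,5,5,8a-tetramethyldecahydronaphthalene-2,4-diol
Conditions: Li, NH3 (l), THF, t-BuOH, −78 °C; then NH4Cl
Reagents that add atoms: none
Why: Dissolving-metal reduction of the hindered ketone should give the thermodynamically preferred equatorial C6 alcohol (the axial position is flanked by the axial methyl groups on C4, C8 and C10), whereas hydride reagents would attack from the open face and give the axial epimer; the terminal alkene is inert and the low temperature suppresses retro-aldol opening.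

Step 13
Reactants: 18 methyl acetoacetate
Product: 19 methyl (2E)-3-{[(trifluoromethyl)sulfonyl]oxy}but-2-enoate
Conditions: Tf2O, aq. Me4NOH, hexanes, 5 °C
Reagents that add atoms: triflic anhydride, O=S(=O)(OS(=O)(=O)C(F)(F)F)C(F)(F)F
Why: O-triflation of the non-chelated tetramethylammonium enolate should give the E enol triflate (triflate trans to the ester), the geometry that is carried into the 13E double bond.

Step 14
Reactants: 17; 19
Product: 21 methyl (2E)-5-[(1S,2S,4R,4aR,8aR)-2,4-dihydroxy-2,5,5,8a-tetramethyldecahydronaphthalen-1-yl]-3-methylpent-2-enoate (CNP0289884.1), via B-alkyl borane 20 (not isolated)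
Conditions: 9-BBN-H (3.5 equiv), THF, 0 °C to rt; then 19, PdCl2(dppf) (5 mol %), AsPh3, aq. K3PO4, DMF, rt
Reagents that add atoms: 9-borabicyclo[3.3.1]nonane, B1C2CCCC1CCC2 (boron of 20 only)
Why: Anti-Markovnikov hydroboration of the vinyl group and B-alkyl Suzuki–Miyaura coupling with retention of the enol triflate geometry should form the C12–C13 bond and deliver the 13E enoate; the free hydroxyl groups are tolerated and no stereocentre is touched.

**Compound list**

1 | (2E)-3,7-dimethylocta-2,6-dienoic acid (geranic acid) | CC(C)=CCC/C(C)=C/C(=O)O | starting material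
2 | (4R)-4-benzyl-1,3-oxazolidin-2-one | O=C1N[C@H](Cc2ccccc2)CO1 | starting material
3 | (2E)-3,7-dimethylocta-2,6-dienoic pivalic anhydride | CC(C)=CCC/C(C)=C/C(=O)OC(=O)C(C)(C)C | intermediate
4 | (4R)-4-benzyl-3-[(2E)-3,7-dimethylocta-2,6-dienoyl]-1,3-oxazolidin-2-one | CC(C)=CCC/C(C)=C/C(=O)N1C(=O)OC[C@H]1Cc1ccccc1 | intermediate
5 | (4R)-4-benzyl-3-[(2E)-7-chloro-3,7-dimethyloct-2-enoyl]-1,3-oxazolidin-2-one | CC(C)(Cl)CCC/C(C)=C/C(=O)N1C(=O)OC[C@H]1Cc1ccccc1 | intermediate
6 | (3E)-pent-3-en-2-one | C/C=C/C(C)=O | starting material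
7 | (3E)-2-(trimethylsilyloxy)penta-1,3-diene | C=C(O[Si](C)(C)C)/C=C/C | intermediate
8 | (4R)-4-benzyl-3-[(2E,10E)-3,7,7-trimethyl-9-oxododeca-2,10-dienoyl]-1,3-oxazolidin-2-one | C/C=C/C(=O)CC(C)(C)CCC/C(C)=C/C(=O)N1C(=O)OC[C@H]1Cc1ccccc1 | intermediate
9 | (4R)-4-benzyl-3-[(2E,8Z,10E)-9-(tert-butyldimethylsilyloxy)-3,7,7-trimethyldodeca-2,8,10-trienoyl]-1,3-oxazolidin-2-one | C/C=C/C(O[Si](C)(C)C(C)(C)C)=C/C(C)(C)CCC/C(C)=C/C(=O)N1C(=O)OC[C@H]1Cc1ccccc1 | intermediate
10 | (4R)-4-benzyl-3-{[4-(tert-butyldimethylsilyloxy)-2,5,5,8a-tetramethyl-1,2,4a,5,6,7,8,8a-octahydronaphthalen-1-yl]carbonyl}-1,3-oxazolidin-2-one; trans-fused; 1-acyl and 2-methyl on the lower face | O=C([C@H]1[C@]2(C)CCCC(C)(C)[C@H]2C(O[Si](C)(C)C(C)(C)C)=C[C@H]1C)N1C(=O)OC[C@H]1Cc1ccccc1 | intermediate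
11 | [4-(tert-butyldimethylsilyloxy)-2,5,5,8a-tetramethyl-1,2,4a,5,6,7,8,8a-octahydronaphthalen-1-yl]methanol; configuration as in 10 | OC[C@H]1[C@]2(C)CCCC(C)(C)[C@H]2C(O[Si](C)(C)C(C)(C)C)=C[C@H]1C | intermediate
12 | 4-(tert-butyldimethylsilyloxy)-2,5,5,8a-tetramethyl-1,2,4a,5,6,7,8,8a-octahydronaphthalene-1-carbaldehyde; configuration as in 10 | O=C[C@H]1[C@]2(C)CCCC(C)(C)[C@H]2C(O[Si](C)(C)C(C)(C)C)=C[C@H]1C | intermediate
13 | tert-butyl[(1-ethenyl-2,5,5,8a-tetramethyl-1,2,4a,5,6,7,8,8a-octahydronaphthalen-4-yl)oxy]dimethylsilane; configuration as in 10 | C=C[C@H]1[C@]2(C)CCCC(C)(C)[C@H]2C(O[Si](C)(C)C(C)(C)C)=C[C@H]1C | intermediate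
14 | 1-ethenyl-2,5,5,8a-tetramethyl-4a,5,6,7,8,8a-hexahydronaphthalen-4(1H)-one; trans-fused; 1-ethenyl on the lower face | C=C[C@H]1[C@]2(C)CCCC(C)(C)[C@H]2C(=O)C=C1C | intermediate
15 | 1-ethenyl-2,5,5,8a-tetramethyl-2-(4,4,5,5-tetramethyl-1,3,2-dioxaborolan-2-yl)octahydronaphthalen-4(1H)-one; boron on the upper face | C=C[C@H]1[C@]2(C)CCCC(C)(C)[C@H]2C(=O)C[C@]1(C)B1OC(C)(C)C(C)(C)O1 | intermediate
16 | 1-ethenyl-2-hydroxy-2,5,5,8a-tetramethyloctahydronaphthalen-4(1H)-one; 2-OH on the upper face | C=C[C@H]1[C@]2(C)CCCC(C)(C)[C@H]2C(=O)C[C@]1(C)O | intermediate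
17 | (1S,2S,4R,4aR,8aR)-1-ethenyl-2,5,5,8a-tetramethyldecahydronaphthalene-2,4-diol | C=C[C@H]1[C@]2(C)CCCC(C)(C)[C@H]2[C@H](O)C[C@]1(C)O | intermediate
18 | methyl acetoacetate | CC(=O)CC(=O)OC | starting material
19 | methyl (2E)-3-{[(trifluoromethyl)sulfonyl]oxy}but-2-enoate | C/C(OS(=O)(=O)C(F)(F)F)=C\C(=O)OC | intermediate
20 | 9-{2-[(1S,2S,4R,4aR,8aR)-2,4-dihydroxy-2,5,5,8a-tetramethyldecahydronaphthalen-1-yl]ethyl}-9-borabicyclo[3.3.1]nonane | C1CC2CCCC(C1)B2CC[C@H]1[C@]2(C)CCCC(C)(C)[C@H]2[C@H](O)C[C@]1(C)O | intermediate
21 | methyl (2E)-5-[(1S,2S,4R,4aR,8aR)-2,4-dihydroxy-2,5,5,8a-tetramethyldecahydronaphthalen-1-yl]-3-methylpent-2-enoate | COC(=O)/C=C(\C)CC[C@H]1[C@]2(C)CCCC(C)(C)[C@H]2[C@H](O)C[C@]1(C)O | target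

**Totals.** Total step count: 14. Longest linear sequence: 12 steps (steps 1, 2, 4 to 12 and 14); steps 3 and 13 make the two side fragments.

**Steps most likely to fail**

Step 6. The Lewis acid may strip the silyl enol ether faster than the hindered β,β-disubstituted imide is attacked. The reaction may also stop after the first bond, and facial control may erode if it has to be run warm. The fallback replaces the cycloaddition by a stepwise annulation. It sets out from 9: a Mukaiyama–Michael addition (TiCl4, CH2Cl2, −78 °C) closes ring A through the same C5–C10 bond under the same chelate control and gives the monocyclic enone imide F1. NaHMDS (THF, −78 °C) then closes ring B by intramolecular Michael addition of the imide enolate (C9) to the enone (C8), giving the keto imide F2. TBSOTf/Et3N regenerates the enol ether towards C7 and gives 10 or its C8 epimer, the silyl enol ether F3. F3 is taken through steps 7 to 9 (alcohol F4, aldehyde F5, vinyl compound F6) and comes back to the route at 14, where C8 is trigonal.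

Step 4. Conjugate addition of 7 to the TiCl4-chelated imide may compete with the alkylation, or the tertiary chloride may eliminate to alkenes. The fallback forms the C4–C5 bond before the auxiliary is attached, so that no chelating imide is present. It sets out from 1: HCl gives the chloro acid F7, which is alkylated with 7 in the presence of excess TiCl4 (the acid being held as its titanium carboxylate) to give, after aqueous work-up, the keto acid F8. Activation of F8 as the mixed pivalic anhydride F9 and acylation of 2 bring the sequence back to the route at 8.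

Step 11. Conjugate borylation may be slow at the hindered, fully substituted β-carbon, and the base may shift the vinyl double bond into conjugation with the enone. The fallback replaces borylation and oxidation by epoxidation and reductive opening. It sets out from 14: Weitz–Scheffer epoxidation (H2O2, NaOH, MeOH, 0 °C) from the face opposite the angular methyl group gives the epoxy ketone F10, and reductive cleavage of its Cα–O bond with SmI2 (THF/MeOH, −78 °C) comes back to the route at 16.

Further compounds
F1 | step 6 | (4R)-4-benzyl-3-({2-[(2E)-but-2-enoyl]-1,3,3-trimethylcyclohexyl}acetyl)-1,3-oxazolidin-2-one (acyl and acetyl chain trans) | C/C=C/C(=O)[C@@H]1C(C)(C)CCC[C@@]1(C)CC(=O)N1C(=O)OC[C@H]1Cc1ccccc1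
F2 | step 6 | (4R)-4-benzyl-3-[(2,5,5,8a-tetramethyl-4-oxodecahydronaphthalen-1-yl)carbonyl]-1,3-oxazolidin-2-one (trans-fused; 2-methyl on the upper face) | O=C([C@H]1[C@]2(C)CCCC(C)(C)[C@H]2C(=O)C[C@@H]1C)N1C(=O)OC[C@H]1Cc1ccccc1
F3 | step 6 | C2 epimer of 10 (2-methyl on the upper face) | O=C([C@H]1[C@]2(C)CCCC(C)(C)[C@H]2C(O[Si](C)(C)C(C)(C)C)=C[C@@H]1C)N1C(=O)OC[C@H]1Cc1ccccc1
F4 | step 6 | C2 epimer of 11 | OC[C@H]1[C@]2(C)CCCC(C)(C)[C@H]2C(O[Si](C)(C)C(C)(C)C)=C[C@@H]1C
F5 | step 6 | C2 epimer of 12 | O=C[C@H]1[C@]2(C)CCCC(C)(C)[C@H]2C(O[Si](C)(C)C(C)(C)C)=C[C@@H]1C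
F6 | step 6 | C2 epimer of 13 | C=C[C@H]1[C@]2(C)CCCC(C)(C)[C@H]2C(O[Si](C)(C)C(C)(C)C)=C[C@@H]1C
F7 | step 4 | (2E)-7-chloro-3,7-dimethyloct-2-enoic acid | CC(C)(Cl)CCC/C(C)=C/C(=O)O
F8 | step 4 | (2E,10E)-3,7,7-trimethyl-9-oxododeca-2,10-dienoic acid | C/C=C/C(=O)CC(C)(C)CCC/C(C)=C/C(=O)O
F9 | step 4 | (2E,10E)-3,7,7-trimethyl-9-oxododeca-2,10-dienoic pivalic anhydride | C/C=C/C(=O)CC(C)(C)CCC/C(C)=C/C(=O)OC(=O)C(C)(C)C
F10 | step 11 | 1-ethenyl-2,3-epoxy-2,5,5,8a-tetramethyloctahydronaphthalen-4(1H)-one (epoxide on the upper face) | C=C[C@H]1[C@]2(C)CCCC(C)(C)[C@H]2C(=O)[C@@H]2O[C@]12C
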